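Birch and elm are the two runs we can read; both charge the same starting complex and protic impurity, so they differ in the incoming ligand, 0.680 against 1.80 equivalents.

all flasks: starting complex 0.10 M

| flask | incoming ligand | protic impurity | remark | time |
|---|---|---|---|---|
| birch | 0.068 M | 0.10 M | run made earlier |  |
| elm | 0.18 M | 0.10 M | run made earlier |  |
| epsilon | 0.0800 M | 0.100 M |  | 12 h |
| theta | 0.120 M | 0.100 M |  | 12 h |
| beta | 0.0500 M | 0.100 M |  | 12 h |

| birch: time / h | birch: complex with one exchanged / % | elm: time / h | elm: complex with one exchanged / % |
|---|---|---|---|
| 2.50 | 22 | 1.00 | 10 |
| 5.00 | 21 | 3.00 | 6 |
| 8.00 | 22 | 6.00 | 5 |
| 10.0 | 20 | 8.00 | 7 |
| 12.0 | 23 | 12.0 | 5 |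

(each reading ± 1.5 percentage points)

- what was read earlier has a scatter of 1.5 percentage points, one standard deviation

- which of these holds the largest part of the starting complex at the end of epsilon (complex with two exchanged / complex with one exchanged / starting complex / complex with three exchanged)
- which of these holds the largest part of the starting complex at the end of theta (complex with two exchanged / complex with one exchanged / starting complex / complex with three exchanged)
- which of these holds the largest part of the starting complex at the end of beta (complex with two exchanged / complex with one exchanged / starting complex / complex with three exchanged)
- final complex with one exchanged in theta, as a percentage of the starting complex charged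

The curve of the complex with one exchanged starts from zero and climbs steeply. In birch the climb is over at the first reading, 2.50 h, and the readings then lie flat around an end-point level of 21.6%. In elm it stands at 10% after 1.00 h and comes down, by 3.00 h, to 5.75%, a drop of 4.2 percentage points against a scatter of 1.5 points, so we read the elm curve as having passed a peak. Both knees lie earlier than 12 h, so we reckon with the level and leave the clock aside. We carry one quantity, the level lost per equivalent of incoming ligand, 14.2% of the starting complex charged per equivalent, read as a straight line through the two levels with starting complex and protic impurity held as in those runs. Theta, at 1.20 equivalents, lies 0.520 equivalents beyond birch, so we draw its curve like elm's, up to an early peak and then down past a knee by about 3.00 h into a level of 14.2%; of the other species the readings tell us nothing.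

The forecast, holding that “the product split depends on equivalents charged, not on time”, names starting complex for epsilon, complex with two exchanged for theta and starting complex for beta as the largest holder, and gives 18% for the theta level, above our figure.

Theta ends at 15.8%, and its largest holder is complex with three exchanged at 29.1%, while 46.7% of its starting complex ended as quenched substrate. The largest holder is complex with one exchanged in epsilon and complex with one exchanged in beta. Our slope took 7.4 points off the birch level for theta, where the flask lies 5.8 points below it.

    complex with one exchanged + incoming ligand ⇌ leaving ligand + complex with two exchanged (K = 0.749, k = 0.0652 /M/s)
    leaving ligand → by-product carried off (k = 0.00379 /s)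
    complex with two exchanged + incoming ligand ⇌ leaving ligand + complex with three exchanged (K = 68.0, k = 0.0925 /M/s)
    protic impurity + starting complex → quenched substrate (k = 0.0180 /M/s)
    starting complex + incoming ligand ⇌ leaving ligand + complex with one exchanged (K = 1.80, k = 0.0741 /M/s)

A neighbour of theta charged with 0.25 M of starting complex has 0.480 equivalents, and the slope, carried across that changed charge, gives 24.4%; the computed flask ends at 23.3%.

The readings come from a simulation on assumed constants; noise was put on by code.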